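**Retrosynthetic overview**
- The target is the N–H pyrrole, released in the last step by acidolysis of its N-Boc derivative.
- Key disconnection: the C2'–C3' bond of the unbranched tricosyl chain on pyrrole C3. Both carbons are plain CH2 groups, so the cut gives two primary alkyl radicals, and C1' keeps the ring-side radical out of conjugation with the pyrrole. The two halves are a pyrrol-3-ylpropanoic acid and docosanoic acid, joined by mixed Kolbe electrolysis.
- The pyrrolylpropanoic acid comes from a 3-bromopyrrole-2-carboxylate by N-Boc protection, Heck coupling with benzyl acrylate, and one hydrogenation that saturates the alkene and frees the acid.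
- No ring is formed: the single pyrrole ring is bought with its C2 ester and C3 bromide in place, and the target has no stereocentre.

Key step: step 4

Remark: chain carbons are numbered C1' to C23' outward from pyrrole C3; the alkene geometry created in step 2 is erased in step 3.

**Route**

Step 1
Reactants: 1 methyl 3-bromo-1H-pyrrole-2-carboxylate
Product: 2 1-tert-butyl 2-methyl 3-bromo-1H-pyrrole-1,2-dicarboxylate
Conditions: Boc2O (1.2 equiv), DMAP (0.1 equiv), MeCN, rt
Reagents that add atoms: di-tert-butyl dicarbonate, CC(C)(C)OC(=O)OC(=O)OC(C)(C)C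
Why: DMAP-catalysed N-acylation (carbamate formation) of the acidic N–H of the ester-bearing pyrrole is routine, and the carbamate further lowers the electron density of the ring for the later anodic step.

Step 2
Reactants: 2 1-tert-butyl 2-methyl 3-bromo-1H-pyrrole-1,2-dicarboxylate; 3 benzyl acrylate
Product: 4 1-tert-butyl 2-methyl 3-[(1E)-3-(benzyloxy)-3-oxoprop-1-en-1-yl]-1H-pyrrole-1,2-dicarboxylate
Conditions: 3 (1.5 equiv), Pd(OAc)2 (5 mol%), P(o-tol)3 (10 mol%), Et3N (2 equiv), DMF, 90 °C
Reagents that add atoms: none
Why: Heck reaction, in which zerovalent palladium formed in situ inserts into the C3–Br bond, the pyrrolylpalladium species adds across the acrylate and syn β-hydride elimination delivers the (E)-enoate, whose geometry is of no consequence because the alkene is saturated next.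

Step 3
Reactants: 4 1-tert-butyl 2-methyl 3-[(1E)-3-(benzyloxy)-3-oxoprop-1-en-1-yl]-1H-pyrrole-1,2-dicarboxylate
Product: 6 3-[1-(tert-butoxycarbonyl)-2-(methoxycarbonyl)-1H-pyrrol-3-yl]propanoic acid, via saturated benzyl ester 5 (not isolated)
Conditions: H2 (1 atm), 10% Pd/C, EtOAc, rt
Reagents that add atoms: none
Why: Heterogeneous catalytic hydrogenation first saturates the conjugated alkene and then hydrogenolyses the benzyl C–O bond in the same flask, while the aromatic N-Boc pyrrole, the methyl ester and the carbamate should be inert at atmospheric pressure.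

Step 4
Reactants: 6 3-[1-(tert-butoxycarbonyl)-2-(methoxycarbonyl)-1H-pyrrol-3-yl]propanoic acid; 7 docosanoic acid
Product: 8 1-tert-butyl 2-methyl 3-tricosyl-1H-pyrrole-1,2-dicarboxylate
Conditions: 7 (6 equiv), NaOMe (0.05 equiv per CO2H), MeOH, 50–55 °C, undivided cell, smooth Pt anode, Pt cathode, constant current ca. 0.2 A cm−2, stopped while the medium is still weakly acidic
Reagents that add atoms: none
Why: Both carboxylates are adsorbed on the Pt anode and oxidised by one electron each, the acyloxy radicals lose CO2, and the resulting primary radicals, 2-(pyrrol-3-yl)ethyl from 6 and henicosyl from 7, combine in the crowded layer at the electrode to form the C2'–C3' bond, while protons are reduced to H2 at the cathode. The closest known reaction type is the mixed Kolbe coupling of a functionalised or 3-arylpropanoic acid with a fatty acid; an acid carrying a pyrrole has to be regarded as untried in it. No ring is closed and no stereocentre is created. Cross-coupling must win over homo-coupling, which the sixfold excess of 7 should secure statistically, and the two symmetric by-products, a C42 alkane and a polar bis-pyrrole diester, should separate easily on silica. The radical pathway must also win over two-electron oxidation to a cation, which is favoured by the CH2 spacer that keeps the ring-side radical centre unconjugated with the pyrrole, together with smooth Pt, high current density and a weakly acidic methanolic medium. The pyrrole ring itself should be spared because the C2 ester and the N-Boc group lower its electron density and the adsorbed carboxylate layer shields the anode.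

Step 5
Reactants: 8 1-tert-butyl 2-methyl 3-tricosyl-1H-pyrrole-1,2-dicarboxylate
Product: 9 methyl 3-tricosyl-1H-pyrrole-2-carboxylate
Conditions: TFA, CH2Cl2, 0 °C to rt
Reagents that add atoms: none
Why: Acidolysis of the tert-butyl carbamate (loss of the tert-butyl cation as 2-methylpropene, then decarboxylation of the N-carboxylic acid) frees the N–H, and the methyl ester and the saturated chain should not be touched by TFA.

**Compound list**
1 | methyl 3-bromo-1H-pyrrole-2-carboxylate | COC(=O)c1[nH]ccc1Br | starting material
2 | 1-tert-butyl 2-methyl 3-bromo-1H-pyrrole-1,2-dicarboxylate | COC(=O)c1c(Br)ccn1C(=O)OC(C)(C)C | intermediate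
3 | benzyl acrylate | C=CC(=O)OCc1ccccc1 | starting material
4 | 1-tert-butyl 2-methyl 3-[(1E)-3-(benzyloxy)-3-oxoprop-1-en-1-yl]-1H-pyrrole-1,2-dicarboxylate | COC(=O)c1c(/C=C/C(=O)OCc2ccccc2)ccn1C(=O)OC(C)(C)C | intermediate
5 | 1-tert-butyl 2-methyl 3-[3-(benzyloxy)-3-oxopropyl]-1H-pyrrole-1,2-dicarboxylate | COC(=O)c1c(CCC(=O)OCc2ccccc2)ccn1C(=O)OC(C)(C)C | intermediate (not isolated)
6 | 3-[1-(tert-butoxycarbonyl)-2-(methoxycarbonyl)-1H-pyrrol-3-yl]propanoic acid | COC(=O)c1c(CCC(=O)O)ccn1C(=O)OC(C)(C)C | intermediate
7 | docosanoic acid | CCCCCCCCCCCCCCCCCCCCCC(=O)O | starting material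
8 | 1-tert-butyl 2-methyl 3-tricosyl-1H-pyrrole-1,2-dicarboxylate | CCCCCCCCCCCCCCCCCCCCCCCc1ccn(C(=O)OC(C)(C)C)c1C(=O)OC | intermediate
9 | methyl 3-tricosyl-1H-pyrrole-2-carboxylate | CCCCCCCCCCCCCCCCCCCCCCCc1cc[nH]c1C(=O)OC | target

**Step count**
Total steps: 5. Longest linear sequence: 5 steps (1 to 9); docosanoic acid 7 is used as purchased.

**Steps most likely to fail**

Step 4 (mixed Kolbe electrolysis). What may go wrong:
- anodic attack on the pyrrole ring;
- two-electron oxidation of the ring-side radical with capture by methanol;
- fouling of the anode by a waxy hydrocarbon film that chokes the current;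
- homo-coupling outrunning cross-coupling.

Methanolysis of the N-Boc group during electrolysis would be harmless, since step 5 removes that group anyway.

Fallback, from 6 back to 8 by olefination: BH3·SMe2 (THF, 0 °C) would reduce the carboxylic acid of 6 selectively to 1-tert-butyl 2-methyl 3-(3-hydroxypropyl)-1H-pyrrole-1,2-dicarboxylate F1. Dess–Martin periodinane (CH2Cl2, rt) would oxidise it to 1-tert-butyl 2-methyl 3-(3-oxopropyl)-1H-pyrrole-1,2-dicarboxylate F2. Commercial 1-bromoicosane and PPh3 (toluene, reflux) would give icosyltriphenylphosphonium bromide F3, which NaHMDS (THF, −78 °C) would convert into icosylidenetriphenylphosphorane F4. Wittig reaction of F4 with F2 would give 1-tert-butyl 2-methyl 3-[(3Z)-tricos-3-en-1-yl]-1H-pyrrole-1,2-dicarboxylate F5. Hydrogenation (H2, Pd/C, EtOAc) would saturate the C3'–C4' alkene and rejoin the route at 8.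

Step 2 (Heck coupling). What may go wrong:
- sluggish oxidative addition into the C3–Br bond next to the C2 ester;
- loss of the N-Boc group under hot basic conditions;
- reductive debromination.

Fallback, from 2 to 5 by sp2–sp3 Negishi coupling: zinc dust (LiCl, THF, 40 °C) would insert into commercial benzyl 3-bromopropanoate to give [3-(benzyloxy)-3-oxopropyl]zinc bromide F6. Pd(OAc)2 with SPhos (THF, 50 °C) would couple F6 with 2 to give 5 directly. Compound 5 would then be isolated and taken on to 6 by the hydrogenolysis of step 3.

Step 3 (hydrogenation and hydrogenolysis). What may go wrong: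
- stalling of the benzyl C–O hydrogenolysis on a catalyst poisoned by phosphine or amine carried over from step 2;
- partial saturation of the pyrrole ring if the reaction is then forced.

Fallback, from 2 to 6 without a benzyl ester: Heck coupling of 2 with acrylic acid (Pd(OAc)2, P(o-tol)3, Et3N, DMF, 90 °C) would give (2E)-3-[1-(tert-butoxycarbonyl)-2-(methoxycarbonyl)-1H-pyrrol-3-yl]prop-2-enoic acid F7. Homogeneous hydrogenation with RhCl(PPh3)3 (H2, benzene–EtOH, rt) would reduce only the alkene and return the route at 6.

**Further compounds**
F1 | step 4 | 1-tert-butyl 2-methyl 3-(3-hydroxypropyl)-1H-pyrrole-1,2-dicarboxylate | COC(=O)c1c(CCCO)ccn1C(=O)OC(C)(C)C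
F2 | step 4 | 1-tert-butyl 2-methyl 3-(3-oxopropyl)-1H-pyrrole-1,2-dicarboxylate | COC(=O)c1c(CCC=O)ccn1C(=O)OC(C)(C)C
F3 | step 4 | icosyltriphenylphosphonium bromide | CCCCCCCCCCCCCCCCCCCC[P+](c1ccccc1)(c1ccccc1)c1ccccc1.[Br-]
F4 | step 4 | icosylidenetriphenylphosphorane | CCCCCCCCCCCCCCCCCCCC=P(c1ccccc1)(c1ccccc1)c1ccccc1
F5 | step 4 | 1-tert-butyl 2-methyl 3-[(3Z)-tricos-3-en-1-yl]-1H-pyrrole-1,2-dicarboxylate | CCCCCCCCCCCCCCCCCCC/C=C\CCc1ccn(C(=O)OC(C)(C)C)c1C(=O)OC
F6 | step 2 | [3-(benzyloxy)-3-oxopropyl]zinc bromide | Br[Zn]CCC(=O)OCc1ccccc1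
F7 | step 3 | (2E)-3-[1-(tert-butoxycarbonyl)-2-(methoxycarbonyl)-1H-pyrrol-3-yl]prop-2-enoic acid | COC(=O)c1c(/C=C/C(=O)O)ccn1C(=O)OC(C)(C)C
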